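**Strategy.** Epoxytwinol A is read as two isochromans (pyran fused to a latent phenol; C1 = O–CH bridgehead, C4 = CH of the inter-half bond) joined C1–C1′ and C4–C4′; the epoxyquinol rings are unveiled last from p-quinone monoketals. The key step is an acid-triggered three-component domino between an all-syn diol carrying an alkynyl acetal and phenol ring B, and (E)-5,5-dimethoxypent-3-en-2-one: the enone end builds pyran A and aromatic ring A de novo, forming the C4a–C8a ring-fusion bond (the later tetrasubstituted C=C of cyclohexenone A), while the acetal end is captured by the second hydroxyl and ring B, forming the C1′–C8a′ bond and closing the cage.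

Key step: step 14

Assumption: 1, 2, 5, 15, 18 and 19 are taken as commercial, and D-(−)-diisopropyl tartrate is taken as the matched ligand for the epoxide face drawn in 25.

Step 1
Reactants: 1 3-bromo-4-methoxyphenol; 2 prop-2-yn-1-ol
Product: 3 3-(5-hydroxy-2-methoxyphenyl)prop-2-yn-1-ol
Conditions: PdCl2(PPh3)2 (3 mol %), CuI (5 mol %), i-Pr2NH, DMF, 70 °C
Reagents that add atoms: none
Why: Sonogashira coupling of the aryl bromide with the terminal alkyne, which tolerates the free phenol and the primary alcohol and creates no stereocentre.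

Step 2
Reactants: 3 3-(5-hydroxy-2-methoxyphenyl)prop-2-yn-1-ol
Product: 4 (Z)-3-(5-hydroxy-2-methoxyphenyl)prop-2-en-1-ol
Conditions: H2 (1 atm), Lindlar catalyst (Pd/CaCO3, Pb-poisoned), quinoline, EtOAc, rt
Reagents that add atoms: none
Why: Lindlar semihydrogenation adds H2 syn on the poisoned palladium surface and should stop at the (Z)-alkene.

Step 3
Reactants: 4 (Z)-3-(5-hydroxy-2-methoxyphenyl)prop-2-en-1-ol; 5 ethyl (R)-3-hydroxybutanoate
Product: 6 (Z)-3-(5-hydroxy-2-methoxyphenyl)prop-2-en-1-yl (R)-3-hydroxybutanoate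
Conditions: 5 (3 equiv), Ti(OEt)4 (20 mol %), toluene, 90 °C, EtOH distilled off
Reagents that add atoms: none
Why: Ti(OEt)4-catalysed transesterification exchanges the ethyl for the allylic ester group without touching the carbinol stereocentre or the phenol.

Step 4
Reactants: 6 (Z)-3-(5-hydroxy-2-methoxyphenyl)prop-2-en-1-yl (R)-3-hydroxybutanoate
Product: 7 (2R,3S)-2-[(1R)-1-hydroxyethyl]-3-(5-hydroxy-2-methoxyphenyl)pent-4-enoic acid
Conditions: LDA (3.3 equiv), THF, −78 °C → 50 °C; aq. HCl
Reagents that add atoms: none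
Why: Ireland–Claisen rearrangement of the ester dianion: the lithium chelate between enolate and β-alkoxide fixes the enolate geometry and lets the allyl unit bond anti to the carbinol methyl (Fráter–Seebach sense, sets C2), and a chair transition state with the (Z)-alkene (aryl axial) sets C3 syn to the carboxyl group.

Step 5
Reactants: 7 (2R,3S)-2-[(1R)-1-hydroxyethyl]-3-(5-hydroxy-2-methoxyphenyl)pent-4-enoic acid
Product: 8 methyl (2R,3S)-2-[(1R)-1-hydroxyethyl]-3-(5-hydroxy-2-methoxyphenyl)pent-4-enoate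
Conditions: TMSCHN2, toluene/MeOH (4:1), 0 °C
Reagents that add atoms: (trimethylsilyl)diazomethane C[Si](C)(C)C=[N+]=[N-]
Why: Methyl esterification with TMSCHN2 should be selective because the carboxylic acid protonates the diazo carbon far faster than the phenol does.

Step 6
Reactants: 8 methyl (2R,3S)-2-[(1R)-1-hydroxyethyl]-3-(5-hydroxy-2-methoxyphenyl)pent-4-enoate
Product: 9 methyl (2R,3S)-2-[(1R)-1-(tert-butyldimethylsilyloxy)ethyl]-3-[5-(tert-butyldimethylsilyloxy)-2-methoxyphenyl]pent-4-enoate
Conditions: TBSOTf (2.4 equiv), 2,6-lutidine, CH2Cl2, −40 → 0 °C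
Reagents that add atoms: tert-butyldimethylsilyl triflate CC(C)(C)[Si](C)(C)OS(=O)(=O)C(F)(F)F
Why: Silyl ether formation masks the secondary alcohol and the phenol, which would otherwise undergo oxypalladation or oxidation in the next step.

Step 7
Reactants: 9 methyl (2R,3S)-2-[(1R)-1-(tert-butyldimethylsilyloxy)ethyl]-3-[5-(tert-butyldimethylsilyloxy)-2-methoxyphenyl]pent-4-enoate
Product: 10 methyl (2R,3S)-2-[(1R)-1-(tert-butyldimethylsilyloxy)ethyl]-3-[5-(tert-butyldimethylsilyloxy)-2-methoxyphenyl]-4-oxopentanoate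
Conditions: PdCl2 (10 mol %), CuCl (1 equiv), O2 (1 atm), DMF/H2O (7:1), rt
Reagents that add atoms: water O; dioxygen O=O
Why: Tsuji–Wacker oxidation converts the terminal alkene into the methyl ketone by Markovnikov hydroxypalladation.

Step 8
Reactants: 10 methyl (2R,3S)-2-[(1R)-1-(tert-butyldimethylsilyloxy)ethyl]-3-[5-(tert-butyldimethylsilyloxy)-2-methoxyphenyl]-4-oxopentanoate
Product: 12 (3R,4S,5R)-3-[(1R)-1-(tert-butyldimethylsilyloxy)ethyl]-4-[5-(tert-butyldimethylsilyloxy)-2-methoxyphenyl]-5-methyloxolan-2-one (all-cis lactone), via hydroxy ester 11 (not isolated)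
Conditions: (S)-2-methyl-CBS-oxazaborolidine (20 mol %), BH3·SMe2, THF, −30 °C; MeOH; then PPTS (cat.), toluene, 60 °C
Reagents that add atoms: none
Why: Corey–Bakshi–Shibata reduction: the (S)-catalyst should give the (R)-carbinol (methyl as small group, reinforced by Felkin–Anh attack anti to the aryl group), and the γ-hydroxy ester then lactonises.

Step 9
Reactants: 12 (3R,4S,5R)-3-[(1R)-1-(tert-butyldimethylsilyloxy)ethyl]-4-[5-(tert-butyldimethylsilyloxy)-2-methoxyphenyl]-5-methyloxolan-2-one
Product: 13 (3R,4S,5R)-3-[(1R)-1-(tert-butyldimethylsilyloxy)ethyl]-4-[5-(tert-butyldimethylsilyloxy)-2-methoxyphenyl]-5-methyloxolan-2-ol (lactol, both anomers)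
Conditions: i-Bu2AlH (1.1 equiv), CH2Cl2, −78 °C; Rochelle salt
Reagents that add atoms: none
Why: Half-reduction of the lactone stops at the tetrahedral aluminium lactolate at −78 °C.

Step 10
Reactants: 13 (3R,4S,5R)-3-[(1R)-1-(tert-butyldimethylsilyloxy)ethyl]-4-[5-(tert-butyldimethylsilyloxy)-2-methoxyphenyl]-5-methyloxolan-2-ol
Product: 14 (2R,3S,4S)-4-[(1R)-1-(tert-butyldimethylsilyloxy)ethyl]-3-[5-(tert-butyldimethylsilyloxy)-2-methoxyphenyl]hex-5-yn-2-ol
Conditions: TMSCHN2 (1.3 equiv), n-BuLi (2.3 equiv), THF, −78 °C → rt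
Reagents that add atoms: (trimethylsilyl)diazomethane C[Si](C)(C)C=[N+]=[N-]
Why: Colvin rearrangement: lithiated TMSCHN2 adds to the open aldehyde form of the lactol, and Peterson-type elimination followed by 1,2-shift of the alkylidene carbene gives the terminal alkyne without epimerising the propargylic centre.

Step 11
Reactants: 14 (2R,3S,4S)-4-[(1R)-1-(tert-butyldimethylsilyloxy)ethyl]-3-[5-(tert-butyldimethylsilyloxy)-2-methoxyphenyl]hex-5-yn-2-ol; 15 triethyl orthoformate
Product: 16 (2R,3S,4S)-7,7-diethoxy-4-[(1R)-1-(tert-butyldimethylsilyloxy)ethyl]-3-[5-(tert-butyldimethylsilyloxy)-2-methoxyphenyl]hept-5-yn-2-ol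
Conditions: EtMgBr (2.2 equiv), THF, 0 °C → rt; 15 (3 equiv), toluene, 90 °C
Reagents that add atoms: none
Why: Bodroux–Chichibabin-type reaction: the alkynylmagnesium bromide displaces one ethoxide of the orthoformate to give the alkynal diethyl acetal.

Step 12
Reactants: 16 (2R,3S,4S)-7,7-diethoxy-4-[(1R)-1-(tert-butyldimethylsilyloxy)ethyl]-3-[5-(tert-butyldimethylsilyloxy)-2-methoxyphenyl]hept-5-yn-2-ol
Product: 17 (2R,3S,4S)-7,7-diethoxy-4-[(1R)-1-hydroxyethyl]-3-(5-hydroxy-2-methoxyphenyl)hept-5-yn-2-ol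
Conditions: Bu4NF (2.5 equiv), THF, 0 °C → rt
Reagents that add atoms: none
Why: Fluoride-mediated desilylation frees the secondary alcohol and the phenol while the acetal is stable to the basic medium.

Step 13
Reactants: 18 2,2-dimethoxyacetaldehyde; 19 1-(triphenyl-λ5-phosphanylidene)propan-2-one
Product: 20 (E)-5,5-dimethoxypent-3-en-2-one
Conditions: CH2Cl2, rt
Reagents that add atoms: none
Why: Wittig olefination with the stabilised acyl ylide should give the (E)-enone.

Step 14
Reactants: 17 (2R,3S,4S)-7,7-diethoxy-4-[(1R)-1-hydroxyethyl]-3-(5-hydroxy-2-methoxyphenyl)hept-5-yn-2-ol; 20 (E)-5,5-dimethoxypent-3-en-2-one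
Product: 23 cage diphenol (two 3-methylisochromans joined C1–C1′ and C4–C4′; 8-hydroxy on ring A; 8′-hydroxy-5′-methoxy on ring B; 1S,3R,4S,1′S,3′R,4′S), via β-alkoxy ketone 21 (not isolated), via isochromanyl acetal 22 (not isolated)
Conditions: 20 (1.5 equiv), Tf2NH (20 mol %), CH2Cl2/(CF3)2CHOH (4:1), 0 → 40 °C
Reagents that add atoms: none
Why: Proposed new method: under the Brønsted acid the hydroxyl next to the alkyne adds reversibly to the enone of 20 (oxa-Michael, 21), the α-CH2 enol of this β-alkoxy ketone attacks the alkyne carbon β to the unmasked aldehyde (Michael addition, forms the C4a–C8a bond), the methyl-side enol then condenses with the aldehyde and the ring aromatises to the phenol of 22, and finally the dimethyl acetal ionises, the second hydroxyl closes an eight-membered (Z)-oxocarbenium ion and ring B attacks it ortho to its OH (forms the C1′–C8a′ bond). The closest known reaction types are the oxa-Michael/aldol-condensation route to 2H-chromenes, the [3+3] benzannulation of ketones with ynals or 3-alkoxy enones, and the oxa-Pictet–Spengler cyclisation; their fusion in one pot is new. Ring closures: pyran A 6-exo-dig, carbocycle A by a six-membered 6-exo-trig aldol followed by dehydration, pyran B 6-endo-trig onto an oxocarbenium ion that is itself part of the new eight-membered ring. The two new stereocentres are the O–CH bridgeheads C1 and C1′; both are dictated by the fixed C4/C4′ pair, because only the epimers with the O–CH carbons cis to the C4 substituents can bridge, and both stay epimerisable under the acid (retro-oxa-Michael before aromatisation, o-quinone-methide ionisation after), so the cage should be the thermodynamic sink. The step needs site selectivity between the two secondary hydroxyls and between the two ketone α-positions, which ring size secures (only the hydroxyl next to the alkyne and only the CH2 enol reach a 6-exo transition state, misadducts revert), and regioselective arylation, which the OMe group para to the phenol OH enforces.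

Step 15
Reactants: 23 cage diphenol
Product: 24 cage bis(p-quinone monoketal) (each ring a 4,4-dimethoxycyclohexa-2,5-dienone; C=O at C8 and C8′, ketal at C5 and C5′)
Conditions: PhI(OAc)2 (3.3 equiv), MeOH, 0 °C → rt
Reagents that add atoms: methanol CO
Why: Oxidative dearomatisation with PhI(OAc)2 in methanol: the p-methoxyphenol ring B gives its monoketal directly and the para-unsubstituted phenol ring A does so after two oxidations, each ketal forming para to the former OH.

Step 16
Reactants: 24 cage bis(p-quinone monoketal)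
Product: 25 cage bis(epoxy enone) (6,7- and 6′,7′-epoxides, each on the ring face anti to the other half)
Conditions: Ph3COOH (3 equiv), NaHMDS (2.2 equiv), D-(−)-diisopropyl tartrate (2.4 equiv), 4 Å MS, toluene, −60 °C
Reagents that add atoms: trityl hydroperoxide OOC(c1ccccc1)(c1ccccc1)c1ccccc1
Why: Weitz–Scheffer (nucleophilic) epoxidation in its tartrate-mediated asymmetric form: the peroxide anion adds to the disubstituted enone C=C of each dienone (the tetrasubstituted C=C is inert) and the chiral sodium tartrate aggregate should direct it to the face anti to the other half, setting both epoxide carbons of each ring.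

Step 17
Reactants: 25 cage bis(epoxy enone)
Product: 26 cage bis(epoxy alcohol) bis(dimethyl ketal) (C8 and C8′ carbinols anti to the epoxides)
Conditions: i-Bu2AlH (2.5 equiv), THF, −78 °C
Reagents that add atoms: none
Why: 1,2-Reduction of the α,β-epoxy enone with i-Bu2AlH: aluminium coordinated to the epoxide oxygen should deliver hydride from the epoxide face, so each carbinol forms anti to its epoxide.

Step 18
Reactants: 26 cage bis(epoxy alcohol) bis(dimethyl ketal)
Product: 27 epoxytwinol A
Conditions: montmorillonite K-10, wet CH2Cl2, rt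
Reagents that add atoms: water O
Why: Acid-catalysed ketal hydrolysis on clay should unveil the two enone carbonyls without opening the epoxides or dehydrating the allylic alcohols.

**Compound list**

1 | 3-bromo-4-methoxyphenol | COc1ccc(O)cc1Br | starting material
2 | prop-2-yn-1-ol | C#CCO | starting material
3 | 3-(5-hydroxy-2-methoxyphenyl)prop-2-yn-1-ol | COc1ccc(O)cc1C#CCO | intermediate
4 | (Z)-3-(5-hydroxy-2-methoxyphenyl)prop-2-en-1-ol | COc1ccc(O)cc1/C=C\CO | intermediate
5 | ethyl (R)-3-hydroxybutanoate | CCOC(=O)C[C@@H](C)O | starting material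
6 | (Z)-3-(5-hydroxy-2-methoxyphenyl)prop-2-en-1-yl (R)-3-hydroxybutanoate | C[C@@H](O)CC(=O)OC/C=C\c1cc(O)ccc1OC | intermediate
7 | (2R,3S)-2-[(1R)-1-hydroxyethyl]-3-(5-hydroxy-2-methoxyphenyl)pent-4-enoic acid | C[C@@H](O)[C@H](C(=O)O)[C@H](C=C)c1cc(O)ccc1OC | intermediate
8 | methyl (2R,3S)-2-[(1R)-1-hydroxyethyl]-3-(5-hydroxy-2-methoxyphenyl)pent-4-enoate | C[C@@H](O)[C@H](C(=O)OC)[C@H](C=C)c1cc(O)ccc1OC | intermediate
9 | methyl (2R,3S)-2-[(1R)-1-(tert-butyldimethylsilyloxy)ethyl]-3-[5-(tert-butyldimethylsilyloxy)-2-methoxyphenyl]pent-4-enoate | C[C@@H](O[Si](C)(C)C(C)(C)C)[C@H](C(=O)OC)[C@H](C=C)c1cc(O[Si](C)(C)C(C)(C)C)ccc1OC | intermediate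
10 | methyl (2R,3S)-2-[(1R)-1-(tert-butyldimethylsilyloxy)ethyl]-3-[5-(tert-butyldimethylsilyloxy)-2-methoxyphenyl]-4-oxopentanoate | C[C@@H](O[Si](C)(C)C(C)(C)C)[C@H](C(=O)OC)[C@H](C(C)=O)c1cc(O[Si](C)(C)C(C)(C)C)ccc1OC | intermediate
11 | methyl (2R,3S,4R)-2-[(1R)-1-(tert-butyldimethylsilyloxy)ethyl]-3-[5-(tert-butyldimethylsilyloxy)-2-methoxyphenyl]-4-hydroxypentanoate | C[C@@H](O[Si](C)(C)C(C)(C)C)[C@H](C(=O)OC)[C@H]([C@@H](C)O)c1cc(O[Si](C)(C)C(C)(C)C)ccc1OC | intermediate
12 | (3R,4S,5R)-3-[(1R)-1-(tert-butyldimethylsilyloxy)ethyl]-4-[5-(tert-butyldimethylsilyloxy)-2-methoxyphenyl]-5-methyloxolan-2-one | C[C@@H](O[Si](C)(C)C(C)(C)C)[C@@H]1C(=O)O[C@H](C)[C@@H]1c1cc(O[Si](C)(C)C(C)(C)C)ccc1OC | intermediate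
13 | (3R,4S,5R)-3-[(1R)-1-(tert-butyldimethylsilyloxy)ethyl]-4-[5-(tert-butyldimethylsilyloxy)-2-methoxyphenyl]-5-methyloxolan-2-ol (both anomers) | C[C@@H](O[Si](C)(C)C(C)(C)C)[C@@H]1C(O)O[C@H](C)[C@@H]1c1cc(O[Si](C)(C)C(C)(C)C)ccc1OC | intermediate
14 | (2R,3S,4S)-4-[(1R)-1-(tert-butyldimethylsilyloxy)ethyl]-3-[5-(tert-butyldimethylsilyloxy)-2-methoxyphenyl]hex-5-yn-2-ol | C[C@@H](O[Si](C)(C)C(C)(C)C)[C@H](C#C)[C@H]([C@@H](C)O)c1cc(O[Si](C)(C)C(C)(C)C)ccc1OC | intermediate
15 | triethyl orthoformate | CCOC(OCC)OCC | starting material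
16 | (2R,3S,4S)-7,7-diethoxy-4-[(1R)-1-(tert-butyldimethylsilyloxy)ethyl]-3-[5-(tert-butyldimethylsilyloxy)-2-methoxyphenyl]hept-5-yn-2-ol | C[C@@H](O[Si](C)(C)C(C)(C)C)[C@H](C#CC(OCC)OCC)[C@H]([C@@H](C)O)c1cc(O[Si](C)(C)C(C)(C)C)ccc1OC | intermediate
17 | (2R,3S,4S)-7,7-diethoxy-4-[(1R)-1-hydroxyethyl]-3-(5-hydroxy-2-methoxyphenyl)hept-5-yn-2-ol | C[C@@H](O)[C@H](C#CC(OCC)OCC)[C@H]([C@@H](C)O)c1cc(O)ccc1OC | intermediate
18 | 2,2-dimethoxyacetaldehyde | COC(OC)C=O | starting material
19 | 1-(triphenyl-λ5-phosphanylidene)propan-2-one | CC(=O)C=P(c1ccccc1)(c1ccccc1)c1ccccc1 | starting material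
20 | (E)-5,5-dimethoxypent-3-en-2-one | CC(=O)/C=C/C(OC)OC | intermediate
21 | (2R,3S,4S)-7,7-diethoxy-4-{(1R)-1-[(2S)-1,1-dimethoxy-4-oxopentan-2-yl]oxyethyl}-3-(5-hydroxy-2-methoxyphenyl)hept-5-yn-2-ol (β-alkoxy ketone) | C[C@@H](O[C@H](C(OC)OC)CC(C)=O)[C@H](C#CC(OCC)OCC)[C@H]([C@@H](C)O)c1cc(O)ccc1OC | intermediate
22 | (1S,3R,4S)-1-(dimethoxymethyl)-4-[(1S,2R)-2-hydroxy-1-(5-hydroxy-2-methoxyphenyl)propyl]-3-methyl-3,4-dihydro-1H-isochromen-8-ol (isochromanyl acetal) | C[C@H]1O[C@H](C(OC)OC)c2c(cccc2O)[C@@H]1[C@H]([C@@H](C)O)c1cc(O)ccc1OC | intermediate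
23 | cage diphenol: two 3-methylisochromans joined C1–C1′ and C4–C4′, 8-OH on ring A, 8′-OH and 5′-OMe on ring B (1S,3R,4S,1′S,3′R,4′S) | C[C@H]1O[C@H]2c3c(cccc3O)[C@@H]1[C@H]1c3c(c(O)ccc3OC)[C@@H]2O[C@@H]1C | intermediate
24 | cage bis(p-quinone monoketal): C8/C8′ carbonyls, C5/C5′ dimethyl ketals, cage stereocentres as in 23 | C[C@H]1O[C@H]2C3=C(C(OC)(OC)C=CC3=O)[C@@H]1[C@H]1C3=C(C(=O)C=CC3(OC)OC)[C@@H]2O[C@@H]1C | intermediate
25 | cage bis(epoxy enone): 24 with 6,7- and 6′,7′-epoxides configured as in 27 | C[C@H]1O[C@H]2C3=C(C(OC)(OC)[C@@H]4O[C@@H]4C3=O)[C@@H]1[C@H]1C3=C(C(=O)[C@H]4O[C@H]4C3(OC)OC)[C@@H]2O[C@@H]1C | intermediate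
26 | cage bis(epoxy alcohol) bis(dimethyl ketal): 25 with C8/C8′ carbinols anti to the epoxides, configured as in 27 | C[C@H]1O[C@H]2C3=C(C(OC)(OC)[C@@H]4O[C@@H]4[C@H]3O)[C@@H]1[C@H]1C3=C([C@H](O)[C@H]4O[C@H]4C3(OC)OC)[C@@H]2O[C@@H]1C | intermediate
27 | epoxytwinol A | C[C@H]1O[C@H]2C3=C(C(=O)[C@@H]4O[C@@H]4[C@H]3O)[C@@H]1[C@H]1C3=C([C@H](O)[C@H]4O[C@H]4C3=O)[C@@H]2O[C@@H]1C | target

**Step count and risks**

Total step count: 18. Longest linear sequence: 17 steps (steps 1–12 and 14–18; step 13 is a one-step side branch).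

Steps most likely to fail:

1. Step 14 (proposed domino). What may go wrong: the unmasked ynal may be consumed by irreversible capture (5-exo conjugate addition of the benzylic-side hydroxyl, Friedel–Crafts alkylation of ring B), 20 may oligomerise, and the eight-membered oxocarbenium closure may be too slow, so that the reversible steps do not funnel to the cage. The fallback uses known reactions one at a time; it sets out from 17 and returns at 23. 17 and 20 are first joined only at the acetal carbon by an oxa-Pictet–Spengler reaction (TMSOTf, CH2Cl2, −40 °C) to give the isochromanyl enone F1. DBU in MeCN then closes the intramolecular oxa-Michael adduct, the dioxocane ketone F2. TsOH·H2O in toluene at 60 °C finally effects the intramolecular Michael addition and aldol aromatisation that give 23.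

2. Step 16. What may go wrong: poor facial selectivity, because the enone C=C lies far from the cage stereocentres and reagent control may be mismatched with the weak bias of the cage.

3. Step 4. What may go wrong: leakage through a boat transition state (axial aryl group of the Z-allyl unit) and β-elimination of the dianion on warming, which would erode the C2/C3 relationship.

Further compounds
F1 | step 14 | isochromanyl enone: 8-hydroxy-5-methoxy-3-methylisochroman with (E)-3-oxobut-1-enyl at C1 and the alkynyl-acetal carbinol chain of 17 at C4 | C[C@@H](O)[C@H](C#CC(OCC)OCC)[C@H]1c2c(c(O)ccc2OC)[C@@H](/C=C/C(C)=O)O[C@@H]1C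
F2 | step 14 | dioxocane ketone: oxa-Michael adduct of F1 with the eight-membered 1,4-dioxocane closed, 2-oxopropyl on the new O–CH carbon | C[C@H]1O[C@@H](CC(C)=O)[C@H]2O[C@H](C)[C@H](c3c2c(O)ccc3OC)[C@H]1C#CC(OCC)OCC
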